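**Plan**
1. Retrosynthesis: after removal of the protecting groups, cut C1–C2 of ring B (the carbocycle of the dihydronaphthalene); then the C8a–C1 aryl–CH2 bond (cross-coupling), the C2–O bond of a leaving group, and the C3=C4 alkene (Wittig). Ring C (the pyranone) goes back to ethyl 3-methylbut-2-enoate and diethyl oxalate.
2. Forward: ring C is made first (steps 1–3). Ring A (the catechol ring, from 2-bromo-4,5-dimethoxybenzaldehyde) receives the C4=C3–C2 chain by Wittig reaction, C2 is oxygenated, ring C is joined through C1, and ring B is closed last.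
3. Enabling feature: C1–H2 sits between C8a of ring A and C4′ of ring C, so it is the γ-position of a vinylogous lactone (C1–C4′=C3′–C2′=O) and a soft carbon acid. C2–C3–C4 is an allyl unit; with a leaving group on C2 it gives an η3-allyl whose only terminus C1 can reach through a six-membered transition state is C2.
4. Stereochemistry: both centres (1R,2S, trans) arise in the ring closure from the racemic carbonate. C2 comes from the allyl face chosen by the chiral ligand on palladium, C1 by 1,2-induction (trans, also the thermodynamic arrangement).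
5. Helpers: the C2 carbonate leaves in the key step; the methoxymethyl ethers and tert-butyl esters fall in one acid treatment at the end, and the C3 methyl ester is never touched.

Key step: step 11

Assumption: the phosphinooxazoline ligand is used in the antipode that favours the (1R,2S) series, as assigned by a test run.

**Route**

Step 1
Reactants: 1 ethyl 3-methylbut-2-enoate; 2 diethyl oxalate
Product: 5 4-methyl-2-oxo-2H-pyran-6-carboxylic acid, via Claisen adduct 3 (not isolated), via ethyl ester 4 (not isolated)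
Conditions: KOEt, Et2O/EtOH, 0 °C to rt; then conc. HCl, 100 °C
Reagents that add atoms: water, O
Why: Vinylogous Claisen condensation of the γ-deprotonated enoate with non-enolisable diethyl oxalate gives the stabilised enolate of 3, and hot acid should lactonise the enol onto the ester and hydrolyse the remaining ethyl ester, the classical entry to 2-pyranone-6-carboxylic acids.

Step 2
Reactants: 5 4-methyl-2-oxo-2H-pyran-6-carboxylic acid
Product: 6 tert-butyl 4-methyl-2-oxo-2H-pyran-6-carboxylate
Conditions: tert-butyl 2,2,2-trichloroacetimidate, BF3·OEt2 (cat.), CH2Cl2/cyclohexane, rt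
Reagents that add atoms: tert-butyl 2,2,2-trichloroacetimidate, CC(C)(C)OC(=N)C(Cl)(Cl)Cl
Why: Acid-catalysed O-tert-butylation of the carboxylic acid by the imidate proceeds without base, so the lactone should stay intact.

Step 3
Reactants: 6 tert-butyl 4-methyl-2-oxo-2H-pyran-6-carboxylate
Product: 7 tert-butyl 4-(bromomethyl)-2-oxo-2H-pyran-6-carboxylate
Conditions: N-bromosuccinimide, 2,2′-azobis(2-methylpropionitrile) (cat.), PhCF3, 80 °C
Reagents that add atoms: N-bromosuccinimide, O=C1CCC(=O)N1Br
Why: Wohl–Ziegler bromination should take the only allylic methyl group, as with 4-methylcoumarins, while the electron-poor ring resists ionic bromination.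

Step 4
Reactants: 8 methyl 2-(triphenyl-λ5-phosphanylidene)acetate (2 equiv.); 9 tert-butyl bromoacetate
Product: 11 4-tert-butyl 1-methyl 2-(triphenyl-λ5-phosphanylidene)butanedioate, via phosphonium bromide 10 (not isolated)
Conditions: EtOAc, reflux
Reagents that add atoms: none
Why: C-alkylation of the stabilised ylide by the α-bromo ester followed by transylidation with the second equivalent of 8 should give the new stabilised ylide.

Step 5
Reactants: 12 2-bromo-4,5-dimethoxybenzaldehyde
Product: 13 2-bromo-4,5-dihydroxybenzaldehyde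
Conditions: BBr3, CH2Cl2, −78 °C to rt; H2O
Reagents that add atoms: none
Why: Aryl methyl ether cleavage by the boron Lewis acid (bromide attack on the O-methyl groups) should free the catechol without affecting aldehyde or aryl bromide.

Step 6
Reactants: 13 2-bromo-4,5-dihydroxybenzaldehyde
Product: 14 2-bromo-4,5-bis(methoxymethoxy)benzaldehyde
Conditions: MOMCl, iPr2NEt, CH2Cl2, 0 °C to rt
Reagents that add atoms: chloromethyl methyl ether, COCCl
Why: O-alkylation of both phenols gives acetal ethers that are stable to base and palladium and fall with acid at the end.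

Step 7
Reactants: 14 2-bromo-4,5-bis(methoxymethoxy)benzaldehyde; 11 4-tert-butyl 1-methyl 2-(triphenyl-λ5-phosphanylidene)butanedioate
Product: 15 4-tert-butyl 1-methyl (2E)-2-{[2-bromo-4,5-bis(methoxymethoxy)phenyl]methylidene}butanedioate
Conditions: toluene, 100 °C
Reagents that add atoms: none
Why: Wittig olefination with an α-substituted stabilised ylide should give the (E)-alkene (aryl trans to CO2Me, cis to the CH2CO2tBu arm), the geometry ring B needs, with the two esters already differentiated.

Step 8
Reactants: 15 4-tert-butyl 1-methyl (2E)-2-{[2-bromo-4,5-bis(methoxymethoxy)phenyl]methylidene}butanedioate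
Product: 16 1-tert-butyl 4-methyl (3E)-3-{[2-bromo-4,5-bis(methoxymethoxy)phenyl]methylidene}-2-hydroxybutanedioate (racemic)
Conditions: KN(SiMe3)2, THF, −78 °C; 2-(phenylsulfonyl)-3-phenyloxaziridine, −78 °C; AcOH
Reagents that add atoms: 2-(phenylsulfonyl)-3-phenyloxaziridine, O=S(=O)(c1ccccc1)N1OC1c1ccccc1
Why: The only acidic C–H is the CH2 that becomes C2, and α-hydroxylation of the resulting potassium dienolate by the N-sulfonyloxaziridine should place oxygen on C2 with the alkene geometry kept at low temperature.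

Step 9
Reactants: 16 1-tert-butyl 4-methyl (3E)-3-{[2-bromo-4,5-bis(methoxymethoxy)phenyl]methylidene}-2-hydroxybutanedioate; 7 tert-butyl 4-(bromomethyl)-2-oxo-2H-pyran-6-carboxylate
Product: 18 1-tert-butyl 4-methyl (3E)-3-{[2-{[6-(tert-butoxycarbonyl)-2-oxo-2H-pyran-4-yl]methyl}-4,5-bis(methoxymethoxy)phenyl]methylidene}-2-hydroxybutanedioate, via arylboronic ester 17 (not isolated)
Conditions: B2pin2, PdCl2(dppf), KOAc, 1,4-dioxane, 85 °C; then 7, CsF, 60 °C
Reagents that add atoms: bis(pinacolato)diboron, CC1(C)OB(OC1(C)C)B1OC(C)(C)C(C)(C)O1 (boron is kept in 17 only)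
Why: Miyaura borylation of the aryl bromide followed by fluoride-promoted Suzuki–Miyaura sp2–sp3 coupling with the benzylic-type bromide (as known for 4-(halomethyl)coumarins) should join ring C through C1 without aqueous base that would open the lactone.

Step 10
Reactants: 18 1-tert-butyl 4-methyl (3E)-3-{[2-{[6-(tert-butoxycarbonyl)-2-oxo-2H-pyran-4-yl]methyl}-4,5-bis(methoxymethoxy)phenyl]methylidene}-2-hydroxybutanedioate
Product: 19 1-tert-butyl 4-methyl (3E)-2-[(tert-butoxycarbonyl)oxy]-3-{[2-{[6-(tert-butoxycarbonyl)-2-oxo-2H-pyran-4-yl]methyl}-4,5-bis(methoxymethoxy)phenyl]methylidene}butanedioate (racemic)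
Conditions: Boc2O, 4-(dimethylamino)pyridine (cat.), CH2Cl2, 0 °C
Reagents that add atoms: di-tert-butyl dicarbonate, CC(C)(C)OC(=O)OC(=O)OC(C)(C)C
Why: Nucleophile-catalysed carbonate formation at the secondary alcohol installs the leaving group, the weaker carbon acid C1–H2 not being acylated under these conditions.

Step 11
Reactants: 19 1-tert-butyl 4-methyl (3E)-2-[(tert-butoxycarbonyl)oxy]-3-{[2-{[6-(tert-butoxycarbonyl)-2-oxo-2H-pyran-4-yl]methyl}-4,5-bis(methoxymethoxy)phenyl]methylidene}butanedioate
Product: 20 2-tert-butyl 3-methyl (1R,2S)-1-[6-(tert-butoxycarbonyl)-2-oxo-2H-pyran-4-yl]-6,7-bis(methoxymethoxy)-1,2-dihydronaphthalene-2,3-dicarboxylate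
Conditions: Pd2(dba)3 (2.5 mol%), 4-tert-butyl-2-[2-(diphenylphosphino)phenyl]-4,5-dihydrooxazole (6 mol%, antipode chosen for the 1R,2S series), CH2Cl2 (0.01 M), rt
Reagents that add atoms: none
Why: Zerovalent palladium ionises the allylic carbonate to an η3-allyl complex over C2–C3–C4, the tert-butoxide released on loss of CO2 deprotonates C1–H (benzylic to ring A and γ to the lactone carbonyl through C4′=C3′ of ring C), and the soft vinylogous enolate attacks terminus C2 on the face opposite to palladium; the closest known type is the Tsuji–Trost asymmetric allylic alkylation in its intramolecular form, together with γ-allylation of 4-methylcoumarin-type lactones. Ring B closes through a six-membered transition state with the allyl C3=C4 ending inside the ring (6-endo attack on the allyl terminus), and the tether secures regiochemistry because attack at C4 would need a four-membered ring and attack through C3′ or oxygen an eight-membered or larger one. C2 is set by the allyl face the chiral P,N-ligand selects, and the racemic carbonate should converge because the ester on C2 lets the complex exchange faces through an O-bound palladium dienolate and C2–H of 19 is itself base-labile (dynamic kinetic asymmetric transformation). C1 is set by 1,2-induction in the closure, the pyranonyl group taking the position trans to the C2 ester, which is also the thermodynamically preferred arrangement in 1-aryl-1,2-dihydronaphthalene-2,3-diesters. The step needs high dilution to suppress intermolecular alkylation at the aryl-bearing terminus C4 and no added base so that the new C1–H and C2–H centres are not equilibrated and the 1,2-dihydronaphthalene does not isomerise.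

Step 12
Reactants: 20 2-tert-butyl 3-methyl (1R,2S)-1-[6-(tert-butoxycarbonyl)-2-oxo-2H-pyran-4-yl]-6,7-bis(methoxymethoxy)-1,2-dihydronaphthalene-2,3-dicarboxylate
Product: 21 (1R,2S)-1-(6-carboxy-2-oxo-2H-pyran-4-yl)-6,7-dihydroxy-3-(methoxycarbonyl)-1,2-dihydronaphthalene-2-carboxylic acid
Conditions: CF3CO2H/CH2Cl2 (1:1), H2O (10 equiv.), 0 °C to rt
Reagents that add atoms: none
Why: Acidolysis should cleave both tert-butyl esters (loss of isobutene) and both methoxymethyl acetals while the methyl ester, the lactone and the two base-sensitive stereocentres are untouched in the acidic medium.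

**Compound list**
1 | ethyl 3-methylbut-2-enoate | CCOC(=O)C=C(C)C | starting material
2 | diethyl oxalate | CCOC(=O)C(=O)OCC | starting material
3 | diethyl 3-methyl-5-oxohex-2-enedioate (potassium enolate in the flask, geometry mobile) | CCOC(=O)C=C(C)CC(=O)C(=O)OCC | intermediate
4 | ethyl 4-methyl-2-oxo-2H-pyran-6-carboxylate | CCOC(=O)c1cc(C)cc(=O)o1 | intermediate
5 | 4-methyl-2-oxo-2H-pyran-6-carboxylic acid | Cc1cc(C(=O)O)oc(=O)c1 | intermediate
6 | tert-butyl 4-methyl-2-oxo-2H-pyran-6-carboxylate | Cc1cc(C(=O)OC(C)(C)C)oc(=O)c1 | intermediate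
7 | tert-butyl 4-(bromomethyl)-2-oxo-2H-pyran-6-carboxylate | BrCc1cc(C(=O)OC(C)(C)C)oc(=O)c1 | intermediate
8 | methyl 2-(triphenyl-λ5-phosphanylidene)acetate | COC(=O)C=P(c1ccccc1)(c1ccccc1)c1ccccc1 | starting material
9 | tert-butyl bromoacetate | CC(C)(C)OC(=O)CBr | starting material
10 | (4-tert-butoxy-1-methoxy-1,4-dioxobutan-2-yl)triphenylphosphonium bromide | COC(=O)C(CC(=O)OC(C)(C)C)[P+](c1ccccc1)(c1ccccc1)c1ccccc1.[Br-] | intermediate
11 | 4-tert-butyl 1-methyl 2-(triphenyl-λ5-phosphanylidene)butanedioate | COC(=O)C(CC(=O)OC(C)(C)C)=P(c1ccccc1)(c1ccccc1)c1ccccc1 | intermediate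
12 | 2-bromo-4,5-dimethoxybenzaldehyde | COc1cc(Br)c(C=O)cc1OC | starting material
13 | 2-bromo-4,5-dihydroxybenzaldehyde | O=Cc1cc(O)c(O)cc1Br | intermediate
14 | 2-bromo-4,5-bis(methoxymethoxy)benzaldehyde | COCOc1cc(Br)c(C=O)cc1OCOC | intermediate
15 | 4-tert-butyl 1-methyl (2E)-2-{[2-bromo-4,5-bis(methoxymethoxy)phenyl]methylidene}butanedioate | COC(=O)/C(CC(=O)OC(C)(C)C)=C/c1cc(OCOC)c(OCOC)cc1Br | intermediate
16 | 1-tert-butyl 4-methyl (3E)-3-{[2-bromo-4,5-bis(methoxymethoxy)phenyl]methylidene}-2-hydroxybutanedioate (racemic) | COC(=O)/C(C(O)C(=O)OC(C)(C)C)=C/c1cc(OCOC)c(OCOC)cc1Br | intermediate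
17 | 1-tert-butyl 4-methyl (3E)-3-{[4,5-bis(methoxymethoxy)-2-(4,4,5,5-tetramethyl-1,3,2-dioxaborolan-2-yl)phenyl]methylidene}-2-hydroxybutanedioate (racemic) | COC(=O)/C(C(O)C(=O)OC(C)(C)C)=C/c1cc(OCOC)c(OCOC)cc1B1OC(C)(C)C(C)(C)O1 | intermediate
18 | 1-tert-butyl 4-methyl (3E)-3-{[2-{[6-(tert-butoxycarbonyl)-2-oxo-2H-pyran-4-yl]methyl}-4,5-bis(methoxymethoxy)phenyl]methylidene}-2-hydroxybutanedioate (racemic) | COC(=O)/C(C(O)C(=O)OC(C)(C)C)=C/c1cc(OCOC)c(OCOC)cc1Cc1cc(C(=O)OC(C)(C)C)oc(=O)c1 | intermediate
19 | 1-tert-butyl 4-methyl (3E)-2-[(tert-butoxycarbonyl)oxy]-3-{[2-{[6-(tert-butoxycarbonyl)-2-oxo-2H-pyran-4-yl]methyl}-4,5-bis(methoxymethoxy)phenyl]methylidene}butanedioate (racemic) | COC(=O)/C(C(OC(=O)OC(C)(C)C)C(=O)OC(C)(C)C)=C/c1cc(OCOC)c(OCOC)cc1Cc1cc(C(=O)OC(C)(C)C)oc(=O)c1 | intermediate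
20 | 2-tert-butyl 3-methyl (1R,2S)-1-[6-(tert-butoxycarbonyl)-2-oxo-2H-pyran-4-yl]-6,7-bis(methoxymethoxy)-1,2-dihydronaphthalene-2,3-dicarboxylate | COC(=O)C1=Cc2cc(OCOC)c(OCOC)cc2[C@@H](c2cc(C(=O)OC(C)(C)C)oc(=O)c2)[C@@H]1C(=O)OC(C)(C)C | intermediate
21 | (1R,2S)-1-(6-carboxy-2-oxo-2H-pyran-4-yl)-6,7-dihydroxy-3-(methoxycarbonyl)-1,2-dihydronaphthalene-2-carboxylic acid | COC(=O)C1=Cc2cc(O)c(O)cc2[C@@H](c2cc(C(=O)O)oc(=O)c2)[C@@H]1C(=O)O | target

**Summary**
Total step count: 12. Longest linear sequence: 8 steps (12 to 21, steps 5–12).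

Steps most likely to fail:

Step 11. The two enantiomeric allyl complexes may not exchange faces fast enough, so that only a kinetic resolution takes place, or closure may be cis-selective or intermolecular. The fallback sets out from 18 and comes back at 20. Compound 18 is oxidised with Dess–Martin periodinane to the α-keto ester F1. Corey–Bakshi–Shibata reduction (catecholborane, the enantiomer of 1-methyl-3,3-diphenyltetrahydro-3H-pyrrolo[1,2-c][1,3,2]oxazaborole that delivers the 2R carbinol, toluene, −78 °C) should give the (2R)-alcohol F2. MsCl/Et3N at −20 °C converts it into the (2R)-methanesulfonate F3. Cs2CO3 in MeCN at 0 °C then closes ring B by intramolecular C-alkylation: the C1 carbanion displaces the sulfonate with inversion to set 2S and, by the same 1,2-induction, the trans 1R centre of 20.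

Step 9. The ortho-substituted arylboronic ester may protodeboronate, and fluoride or acetate may attack the bromomethyl lactone before cross-coupling occurs. The fallback sets out from 16 (with 7) and comes back at 18. Compound 16 is stannylated with Me3SnSnMe3 and Pd(PPh3)4 (toluene, 100 °C) to the aryltrimethylstannane F4, which is joined to 7 by a base-free Stille coupling (Pd2(dba)3, tri(2-furyl)phosphine, toluene, 60 °C).

Step 8. The potassium dienolate may take up oxygen at the γ-carbon or lose its alkene geometry, and the product alkoxide may isomerise to the 2-oxo ester under the basic conditions. The fallback sets out from 15 and comes back at 16. Compound 15 is converted with LiN(iPr)2 and tBuMe2SiCl (THF/DMPU, −78 °C) into the silyl ketene acetal F5. Rubottom oxidation of its electron-rich C=C (mCPBA, NaHCO3, CH2Cl2, −20 °C) gives the α-silyloxy ester F6, and HF·pyridine removes silicon to give 16; oxygen is thus delivered to a neutral nucleophile and no free alkoxide meets base.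

**Further compounds**
F1 | step 11 | 1-tert-butyl 4-methyl (3E)-3-{[2-{[6-(tert-butoxycarbonyl)-2-oxo-2H-pyran-4-yl]methyl}-4,5-bis(methoxymethoxy)phenyl]methylidene}-2-oxobutanedioate | COC(=O)/C(C(=O)C(=O)OC(C)(C)C)=C/c1cc(OCOC)c(OCOC)cc1Cc1cc(C(=O)OC(C)(C)C)oc(=O)c1
F2 | step 11 | 1-tert-butyl 4-methyl (2R,3E)-3-{[2-{[6-(tert-butoxycarbonyl)-2-oxo-2H-pyran-4-yl]methyl}-4,5-bis(methoxymethoxy)phenyl]methylidene}-2-hydroxybutanedioate | COC(=O)/C([C@@H](O)C(=O)OC(C)(C)C)=C/c1cc(OCOC)c(OCOC)cc1Cc1cc(C(=O)OC(C)(C)C)oc(=O)c1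
F3 | step 11 | 1-tert-butyl 4-methyl (2R,3E)-3-{[2-{[6-(tert-butoxycarbonyl)-2-oxo-2H-pyran-4-yl]methyl}-4,5-bis(methoxymethoxy)phenyl]methylidene}-2-[(methylsulfonyl)oxy]butanedioate | COC(=O)/C([C@@H](OS(C)(=O)=O)C(=O)OC(C)(C)C)=C/c1cc(OCOC)c(OCOC)cc1Cc1cc(C(=O)OC(C)(C)C)oc(=O)c1
F4 | step 9 | 1-tert-butyl 4-methyl (3E)-3-{[4,5-bis(methoxymethoxy)-2-(trimethylstannyl)phenyl]methylidene}-2-hydroxybutanedioate | COC(=O)/C(C(O)C(=O)OC(C)(C)C)=C/c1cc(OCOC)c(OCOC)cc1[Sn](C)(C)C
F5 | step 8 | methyl (2E)-3-[2-bromo-4,5-bis(methoxymethoxy)phenyl]-2-{2-tert-butoxy-2-[(tert-butyldimethylsilyl)oxy]ethenyl}prop-2-enoate | COC(=O)/C(C=C(OC(C)(C)C)O[Si](C)(C)C(C)(C)C)=C/c1cc(OCOC)c(OCOC)cc1Br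
F6 | step 8 | 1-tert-butyl 4-methyl (3E)-3-{[2-bromo-4,5-bis(methoxymethoxy)phenyl]methylidene}-2-[(tert-butyldimethylsilyl)oxy]butanedioate | COC(=O)/C(C(O[Si](C)(C)C(C)(C)C)C(=O)OC(C)(C)C)=C/c1cc(OCOC)c(OCOC)cc1Br
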